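The five-membered lactone (O–C7–C8–C17–C19) is a β-hydroxy lactone: the tertiary C8 carbinol lies β to the C19 carbonyl, so C8–C17 is an aldol bond between a propanoate on the C7 oxygen and a C8 ketone of the ten-membered ring. Everything rests on that disconnection. In one operation, samarium diiodide converts the C7 2-bromopropanoate of 33 into a samarium enolate that adds to the neighbouring ketone, closing the lactone and setting C8 and C17. The precursor 33 is the fully assembled ring A/ten-ring bicycle (Diels–Alder ring A, Nozaki–Hiyama–Kishi closure at C5–C6) carrying the C6 chloride, the C9 silyl ether, the masked enone and a free C8 ketone.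

Key step: step 26

Remarks on the chemistry (one line each):
- Numbering: the briarane numbering of the target is used for every intermediate (C1 quaternary CMe, C2, C3, C4, C5 with methylene C16, C6 to C10, ring A C10–C11–C12–C13–C14–C1, lactone C17/C18/C19, methyls C15 on C1 and C20 on C11); the SMILES fix the absolute configuration.
- Assumption: the (R)-prolinol-derived oxazaborolidinium ion is taken to direct the diene to the dienophile face that gives 4 as drawn (formyl C–H···O model for 2-substituted enals); if the sense is opposite, the (S)-catalyst is used and nothing else changes.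
- The C11 centre of 4–22 and the bromine-bearing carbon of 31–33 are of no consequence; both are planarised later (steps 17 and 26), and commercial racemic 2-bromopropanoyl bromide is used.
- Protecting-group design: the tertiary C11 hydroxyl is left free from step 18 on (flanked by the ketal carbon and C10, it should be inert to the reagents used), so the end game is one acidic fluoride step and one acetylation. The C8 ketone is unveiled last by a neutral oxidation.

Step 1
Reactants: 1 pent-1-en-3-one
Product: 2 (Z)-tert-butyldimethyl(penta-1,3-dien-3-yloxy)silane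
Conditions: TBSOTf, Et3N, Et2O, 0 °C
Reagents that add atoms: tert-butyldimethylsilyl trifluoromethanesulfonate, CC(C)(C)[Si](C)(C)OS(=O)(=O)C(F)(F)F
Why: Soft enolisation (silyl triflate/amine) on the ethyl side of the enone should give the 2-silyloxy diene as the (Z)-enol ether, whose methyl group is cis to oxygen and therefore "outside" in the s-cis diene.

Step 2
Reactants: 2 (Z)-tert-butyldimethyl(penta-1,3-dien-3-yloxy)silane; 3 ethyl (2E)-3-methyl-4-oxobut-2-enoate
Product: 4 ethyl 6-formyl-2,6-dimethyl-3-[(tert-butyldimethylsilyl)oxy]cyclohex-3-ene-1-carboxylate (formyl C2 on C1 trans to the ester C9 on C10; C11 methyl cis to formyl)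
Conditions: (R)-o-tolyl-CBS oxazaborolidine·Tf2NH (10 mol %), CH2Cl2, −78 °C
Reagents that add atoms: none
Why: Catalytic enantioselective Diels–Alder reaction of a 2-substituted enal on a cationic oxazaborolidine, in which the nucleophilic diene terminus C11 should bond to C10 (β to the formyl group, silyloxy carbon para to C1), the E geometry of 3 fixes C2 and C9 trans, the catalyst selects the face that sets C1 and C10, and the endo-derived C11 centre is immaterial.

Step 3
Reactants: 4 ring-A aldehyde ester
Product: 5 ethyl 6-(1-hydroxyethyl)-2,6-dimethyl-3-[(tert-butyldimethylsilyl)oxy]cyclohex-3-ene-1-carboxylate (both C2 carbinol epimers)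
Conditions: MeMgBr, THF, −78 °C; NH4Cl quench at −78 °C
Reagents that add atoms: methylmagnesium bromide, C[Mg]Br
Why: Grignard addition is far faster to the aldehyde than to the hindered ester at −78 °C, and the uncontrolled carbinol centre is removed by oxidation in step 4.

Step 4
Reactants: 5 C2 carbinol
Product: 6 ethyl 6-acetyl-2,6-dimethyl-3-[(tert-butyldimethylsilyl)oxy]cyclohex-3-ene-1-carboxylate
Conditions: Dess–Martin periodinane, NaHCO3, CH2Cl2, 0 °C → rt
Reagents that add atoms: none
Why: Buffered Dess–Martin oxidation of the secondary alcohol should give the methyl ketone (C2 carbonyl, C3 methyl) without touching the silyl enol ether or the ester.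

Step 5
Reactants: 6 methyl ketone; 7 2,3-dibromoprop-1-ene
Product: 8 ethyl 6-(4-bromopent-4-enoyl)-2,6-dimethyl-3-[(tert-butyldimethylsilyl)oxy]cyclohex-3-ene-1-carboxylate
Conditions: LDA, THF, −78 °C; then 7, DMPU, −78 → −40 °C
Reagents that add atoms: none
Why: Kinetic lithium enolate alkylation, in which the methyl group is the only enolisable position of the ketone (C1 is quaternary) and is deprotonated faster than the hindered ester α-CH, and the enolate should displace the allylic bromide by SN2 while the vinylic bromide is inert.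

Step 6
Reactants: 8 bromoalkenyl ketone
Product: 9 ethyl 6-[(1R)-4-bromo-1-hydroxypent-4-enyl]-2,6-dimethyl-3-[(tert-butyldimethylsilyl)oxy]cyclohex-3-ene-1-carboxylate (C2 alcohol, 2R)
Conditions: (S)-Me-CBS (0.3 equiv), BH3·SMe2, THF, −20 °C; MeOH quench
Reagents that add atoms: none
Why: Corey–Bakshi–Shibata reduction with the quaternary C1 as the large and the C3 methylene as the small ketone substituent, so that the (S)-catalyst should deliver hydride to the face giving the 2R carbinol of the target, while ester, enol ether and bromoalkene are inert at this temperature.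

Step 7
Reactants: 9 C2 alcohol
Product: 10 ethyl 6-[(1R)-4-bromo-1-[(tert-butyldimethylsilyl)oxy]pent-4-enyl]-2,6-dimethyl-3-[(tert-butyldimethylsilyl)oxy]cyclohex-3-ene-1-carboxylate
Conditions: TBSOTf, 2,6-lutidine, CH2Cl2, −78 → 0 °C
Reagents that add atoms: tert-butyldimethylsilyl trifluoromethanesulfonate, CC(C)(C)[Si](C)(C)OS(=O)(=O)C(F)(F)F
Why: Silyl triflate silylation is needed for the neopentyl-type secondary alcohol and also blocks lactonisation onto the C9 ester.

Step 8
Reactants: 10 C2 silyl ether ester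
Product: 11 C9 primary alcohol (the ester of 10 reduced to CH2OH)
Conditions: DIBAL-H, CH2Cl2, −78 → −20 °C; Rochelle salt
Reagents that add atoms: none
Why: Hydride reduction of the ester to the primary alcohol, with silyl enol ether, silyl ether and bromoalkene inert to DIBAL.

Step 9
Reactants: 11 C9 primary alcohol
Product: 12 C9 aldehyde (carbaldehyde on C10)
Conditions: Dess–Martin periodinane, pyridine, CH2Cl2, 0 °C
Reagents that add atoms: none
Why: Pyridine-buffered Dess–Martin oxidation should give the aldehyde without epimerising C10 or cleaving the silyl enol ether.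

Step 10
Reactants: 12 C9 aldehyde
Product: 13 C9 allylic alcohol (1-substituted prop-2-en-1-ol; vinyl carbon = C8; C9 as in the target)
Conditions: CH2=CHMgBr, THF, −78 °C
Reagents that add atoms: vinylmagnesium bromide, C=C[Mg]Br
Why: Felkin–Anh addition of the Grignard reagent to the α-branched aldehyde, in which the quaternary C1 is the large and C11 the medium substituent on C10, so the nucleophile should enter anti to C1 and give the C9 hydroxyl syn to C11 in the extended C8–C9–C10–C1 chain, as in the target.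

Step 11
Reactants: 13 C9 allylic alcohol
Product: 14 2,9-bis-O-TBS ether of 13 (ring A still the C12 silyl enol ether)
Conditions: TBSOTf, 2,6-lutidine, CH2Cl2, −78 °C
Reagents that add atoms: tert-butyldimethylsilyl trifluoromethanesulfonate, CC(C)(C)[Si](C)(C)OS(=O)(=O)C(F)(F)F
Why: Low-temperature silyl triflate silylation protects the hindered allylic C9 hydroxyl with the group it keeps until the end.

Step 12
Reactants: 14 tris-silyl compound
Product: 16 ring-A enone (C12 ketone conjugated with C13=C14 and C11–H) with 2,9-bis-O-TBS groups, via C13 phenylselanyl ketone 15 (not isolated)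
Conditions: PhSeCl, CH2Cl2, −78 °C; then 30% H2O2, pyridine, 0 °C → rt
Reagents that add atoms: none
Why: Selenenylation of the silyl enol ether at C13 followed by oxidation and selenoxide syn-elimination (Reich–Sharpless) should give the C13=C14 enone, the only β-hydrogens being on C14, and avoids palladium in the presence of the bromoalkene.

Step 13
Reactants: 16 ring-A enone
Product: 17 C8 aldehyde (α-silyloxy aldehyde; the C9 vinyl group cleaved to CHO)
Conditions: OsO4 (cat.), NaIO4, 2,6-lutidine, dioxane/H2O, rt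
Reagents that add atoms: osmium tetroxide (catalytic, re-oxidised), O=[Os](=O)(=O)=O; sodium periodate, [Na+].[O-]I(=O)(=O)=O
Why: Lemieux–Johnson cleavage, in which osmylation should occur at the monosubstituted vinyl group because the enone double bond is electron-poor and the bromoalkene is deactivated, and the buffered conditions should not epimerise C9.

Step 14
Reactants: 18 1-methoxy-4-[(prop-2-yn-1-yloxy)methyl]benzene
Product: 19 (E)-2-[3-(4-methoxybenzyloxy)prop-1-enyl]-4,4,5,5-tetramethyl-1,3,2-dioxaborolane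
Conditions: pinacolborane, Cp2Zr(H)Cl (5 mol %), Et3N (cat.), 60 °C
Reagents that add atoms: pinacolborane, CC1(C)OBOC1(C)C
Why: Zirconocene-catalysed syn hydroboration of the terminal alkyne places boron on the terminal carbon and gives the (E)-alkenylboronate.

Step 15
Reactants: 17 C8 aldehyde; 19 (E)-alkenylboronate
Product: 21 homoallylic alcohol (C8–OH, C7–OPMB, C6=CH2; 7,8-anti and 8,9-anti), via E-γ-alkoxyallylboronate 20 (not isolated)
Conditions: [Ir(cod)(PPh2Me)2]PF6 (3 mol %, H2-activated), THF, rt; then 17, toluene, 0 °C → rt; triethanolamine work-up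
Reagents that add atoms: none
Why: Iridium-catalysed double-bond migration turns 19 into the (E)-γ-alkoxyallylboronate, which adds to the aldehyde through a chair transition state (allylboration), the E geometry giving the 7,8-anti relationship and Felkin–Anh attack anti to the C9 silyloxy group giving 8,9-anti, so that the C7 oxygen ends 1,3-syn to the C9 oxygen as the target requires (C8 is oxidised later).

Step 16
Reactants: 21 homoallylic alcohol
Product: 22 8-O-triethylsilyl ether of 21
Conditions: TESOTf, 2,6-lutidine, CH2Cl2, −78 °C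
Reagents that add atoms: triethylsilyl trifluoromethanesulfonate, CC[Si](CC)(CC)OS(=O)(=O)C(F)(F)F
Why: Silyl triflate silylation of the hindered C8 hydroxyl with a group that can later be removed in the presence of the TBS ethers, the enone not being enolised by 2,6-lutidine at −78 °C.

Step 17
Reactants: 22 8-O-TES enone
Product: 23 α′-hydroxy enone (C11 tertiary OH cis to H-10, C20 methyl cis to the C10 side chain)
Conditions: KHMDS, THF, −78 °C; then 2-(phenylsulfonyl)-3-phenyloxaziridine, −78 °C
Reagents that add atoms: 2-(phenylsulfonyl)-3-phenyloxaziridine (Davis reagent), O=S(=O)(N1OC1c1ccccc1)c1ccccc1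
Why: Enolate oxidation with the Davis oxaziridine, in which KHMDS removes the only acidic hydrogen (C11–H, C1 being quaternary) and the cross-conjugated dienolate should be hydroxylated on the face opposite the C10 side chain and the axial C15 methyl, which sets C11 as in the target.

Step 18
Reactants: 23 α′-hydroxy enone
Product: 25 C12 ethylene ketal with free C11 hydroxyl, via 11-O-trimethylsilyl ketal 24 (not isolated)
Conditions: (TMSOCH2)2, TMSOTf (cat.), CH2Cl2, −78 → −20 °C; then K2CO3, MeOH, 0 °C
Reagents that add atoms: 1,2-bis(trimethylsilyloxy)ethane, C[Si](C)(C)OCCO[Si](C)(C)C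
Why: Noyori ketalisation under aprotic conditions should mask the hindered enone carbonyl without harming the silyl and p-methoxybenzyl ethers (no double-bond migration is possible because C1 is quaternary), and the methanolic carbonate treatment cleaves the silyl ether formed at the tertiary C11 hydroxyl.

Step 19
Reactants: 25 C12 ketal
Product: 26 seco C6 aldehyde (7-OPMB, 8-OTES, 9-OTBS; C5 vinyl bromide)
Conditions: OsO4 (cat.), NaIO4, 2,6-lutidine, dioxane/H2O, rt
Reagents that add atoms: osmium tetroxide (catalytic, re-oxidised), O=[Os](=O)(=O)=O; sodium periodate, [Na+].[O-]I(=O)(=O)=O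
Why: Lemieux–Johnson cleavage, in which the terminal vinyl group should be osmylated much faster than the ring double bond (flanked by the quaternary C1 and the spiro-ketal carbon) and than the bromoalkene.

Step 20
Reactants: 26 seco C6 aldehyde
Product: 27 ten-membered allylic alcohol (C5–C6 bond formed, exocyclic C5=C16, C6–OH syn to C7–OPMB)
Conditions: CrCl2 (10 equiv), NiCl2 (10 mol %), DMSO/THF, 0.003 M, rt → 50 °C
Reagents that add atoms: none
Why: Nozaki–Hiyama–Kishi reaction, in which nickel-catalysed activation of the C5–Br bond and transmetallation to chromium(III) give an alkenylchromium species that adds only to the aldehyde and at high dilution should close the ten-membered ring; the C6 carbinol is expected syn to the C7 ether (chromium chelated by the α-p-methoxybenzyloxy group), the epimer needed for invertive chlorination.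

Step 21
Reactants: 27 ten-membered allylic alcohol
Product: 28 C6 chloride (inverted at C6, anti to the C7 oxygen)
Conditions: PPh3, Cl3CC(O)CCl3, CH2Cl2, −20 → 0 °C
Reagents that add atoms: hexachloroacetone, O=C(C(Cl)(Cl)Cl)C(Cl)(Cl)Cl
Why: Appel-type chlorination under Magid conditions, in which the alkoxyphosphonium salt of the secondary allylic alcohol should be displaced by chloride by SN2 with inversion and without allylic transposition, the hindered tertiary C11 hydroxyl being unreactive.

Step 22
Reactants: 28 C6 chloride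
Product: 29 chlorohydrin (free C7 hydroxyl)
Conditions: DDQ, CH2Cl2/pH 7 buffer, 0 °C
Reagents that add atoms: none
Why: Oxidative cleavage of the p-methoxybenzyl ether by DDQ under neutral buffered conditions should free the C7 hydroxyl without affecting the silyl ethers, the allylic chloride or the ketal.

Step 23
Reactants: 29 chlorohydrin; 30 2-bromopropanoyl bromide
Product: 31 C7 2-bromopropanoate (both epimers at the bromine-bearing carbon)
Conditions: pyridine, CH2Cl2, −20 → 0 °C
Reagents that add atoms: none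
Why: Acylation of the secondary C7 hydroxyl by the acyl bromide with pyridine, the tertiary C11 hydroxyl being too hindered to compete and both bromide epimers being usable because that carbon becomes the enolate carbon in step 26.

Step 24
Reactants: 31 C7 2-bromopropanoate
Product: 32 C8 alcohol
Conditions: HF·pyridine, pyridine, THF, 0 °C
Reagents that add atoms: none
Why: Buffered HF·pyridine should cleave the triethylsilyl ether selectively in the presence of the two bulkier tert-butyldimethylsilyl ethers, under conditions that spare the α-bromo ester, the allylic chloride and the ketal.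

Step 25
Reactants: 32 C8 alcohol
Product: 33 C8 ketone with C6 chloride and C7 2-bromopropanoate (key-step precursor)
Conditions: Dess–Martin periodinane, NaHCO3, CH2Cl2, 0 °C → rt; used without delay
Reagents that add atoms: none
Why: Neutral Dess–Martin oxidation unveils the C8 ketone last, so that the base-sensitive α-acyloxy β-chloro ketone never meets an acylation base and C7 and C9 are not epimerised.

Step 26
Reactants: 33 C8 ketone with C6 chloride and C7 2-bromopropanoate
Product: 34 protected tricyclic hydroxy-lactone (C8–C17 bond formed; C8–OH trans to H-7; C18 methyl cis to the C8 hydroxyl)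
Conditions: SmI2 (2.5 equiv), THF, −78 °C, 0.005 M; NH4Cl (aq)
Reagents that add atoms: none
Why: Two single-electron transfers from SmI2 cleave the C–Br bond of the 2-bromopropanoate and give a samarium(III) ester enolate whose carbon C17 adds to the adjacent C8 carbonyl, the samarium alkoxide of the β-hydroxy γ-lactone being protonated on work-up. The closest known reaction type is the SmI2-promoted intramolecular Reformatsky reaction of α-bromoacyloxy ketones and aldehydes to β-hydroxy lactones. The five-membered lactone closes in a 5-exo-trig mode at the C8 carbonyl (enolendo with respect to the enolate), the C7 oxygen tether allowing no other regiochemistry. C8: the tethered enolate can reach only the carbonyl face syn to O7, and the ten-membered ring should present the face reached with an anti-type C6–C7–C8–C9 torsion (the cis-fused alternative needs this ring bond nearly eclipsed), which gives H-7 and the C8 hydroxyl trans. C17: samarium bridging the enolate oxygen and the ketone oxygen in a six-membered chelate fused to the forming ring places the methyl of the (Z)-enolate on the side of the new C8–O bond, so the methyl should end cis to the hydroxyl, and both bromide epimers converge on the same enolate. The step needs C–Br reduction to be faster than reduction of the ketone (a ketyl would expel the C7 acyloxy group) or of the allylic chloride, which the high reduction rate of α-bromo esters at −78 °C without HMPA should secure, while the C12 carbonyl is masked as its dioxolane.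

Step 27
Reactants: 34 protected tricyclic hydroxy-lactone
Product: 35 2,9-di-O-deacetyl target (C2, C8, C9, C11 hydroxyls free, enone restored)
Conditions: 48% aq. HF, MeCN, 0 °C → rt
Reagents that add atoms: water, O
Why: Aqueous HF in acetonitrile should cleave both tert-butyldimethylsilyl ethers and hydrolyse the allylic dioxolane in one operation, under acidic, non-basic conditions that avoid retro-aldol opening or translactonisation of the β-hydroxy lactone and leave the allylic chloride intact.

Step 28
Reactants: 35 2,9-di-O-deacetyl target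
Product: 36 CNP0261648.1 (target)
Conditions: Ac2O, pyridine, DMAP (cat.), CH2Cl2, 0 °C
Reagents that add atoms: acetic anhydride, CC(=O)OC(C)=O
Why: Acetylation of the two secondary hydroxyls at C2 and C9 under mild DMAP catalysis, the tertiary hydroxyls at C8 and C11 being too hindered to react, should give the target.

Compound list
1 | pent-1-en-3-one | CCC(=O)C=C | starting material
2 | (Z)-tert-butyldimethyl(penta-1,3-dien-3-yloxy)silane | C/C=C(\O[Si](C)(C)C(C)(C)C)C=C | intermediate
3 | ethyl (2E)-3-methyl-4-oxobut-2-enoate | CCOC(=O)/C=C(\C)C=O | starting material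
4 | ethyl 6-formyl-2,6-dimethyl-3-(TBS-oxy)cyclohex-3-ene-1-carboxylate (formyl trans to ester, 2-methyl cis to formyl) | O=C[C@@]1(C)CC=C(O[Si](C)(C)C(C)(C)C)[C@@H](C)[C@@H]1C(=O)OCC | intermediate
5 | ethyl 6-(1-hydroxyethyl)-2,6-dimethyl-3-(TBS-oxy)cyclohex-3-ene-1-carboxylate (carbinol epimers) | CC(O)[C@@]1(C)CC=C(O[Si](C)(C)C(C)(C)C)[C@@H](C)[C@@H]1C(=O)OCC | intermediate
6 | ethyl 6-acetyl-2,6-dimethyl-3-(TBS-oxy)cyclohex-3-ene-1-carboxylate | CC(=O)[C@@]1(C)CC=C(O[Si](C)(C)C(C)(C)C)[C@@H](C)[C@@H]1C(=O)OCC | intermediate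
7 | 2,3-dibromoprop-1-ene | C=C(Br)CBr | starting material
8 | ethyl 6-(4-bromopent-4-enoyl)-2,6-dimethyl-3-(TBS-oxy)cyclohex-3-ene-1-carboxylate | C=C(Br)CCC(=O)[C@@]1(C)CC=C(O[Si](C)(C)C(C)(C)C)[C@@H](C)[C@@H]1C(=O)OCC | intermediate
9 | ethyl 6-[(1R)-4-bromo-1-hydroxypent-4-enyl]-2,6-dimethyl-3-(TBS-oxy)cyclohex-3-ene-1-carboxylate | C=C(Br)CC[C@@H](O)[C@@]1(C)CC=C(O[Si](C)(C)C(C)(C)C)[C@@H](C)[C@@H]1C(=O)OCC | intermediate
10 | 2-O-TBS ether of 9 | C=C(Br)CC[C@@H](O[Si](C)(C)C(C)(C)C)[C@@]1(C)CC=C(O[Si](C)(C)C(C)(C)C)[C@@H](C)[C@@H]1C(=O)OCC | intermediate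
11 | C9 primary alcohol (ester of 10 reduced to CH2OH) | C=C(Br)CC[C@@H](O[Si](C)(C)C(C)(C)C)[C@@]1(C)CC=C(O[Si](C)(C)C(C)(C)C)[C@@H](C)[C@@H]1CO | intermediate
12 | C9 aldehyde | C=C(Br)CC[C@@H](O[Si](C)(C)C(C)(C)C)[C@@]1(C)CC=C(O[Si](C)(C)C(C)(C)C)[C@@H](C)[C@@H]1C=O | intermediate
13 | C9 allylic alcohol (Felkin adduct, C9 as in the target) | C=C(Br)CC[C@@H](O[Si](C)(C)C(C)(C)C)[C@@]1(C)CC=C(O[Si](C)(C)C(C)(C)C)[C@@H](C)[C@@H]1[C@@H](O)C=C | intermediate
14 | 2,9-bis-O-TBS C12 silyl enol ether | C=C(Br)CC[C@@H](O[Si](C)(C)C(C)(C)C)[C@@]1(C)CC=C(O[Si](C)(C)C(C)(C)C)[C@@H](C)[C@@H]1[C@@H](O[Si](C)(C)C(C)(C)C)C=C | intermediate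
15 | C13 phenylselanyl C12 ketone (C13 epimers) | C=C(Br)CC[C@@H](O[Si](C)(C)C(C)(C)C)[C@@]1(C)CC([Se]c2ccccc2)C(=O)[C@@H](C)[C@@H]1[C@@H](O[Si](C)(C)C(C)(C)C)C=C | intermediate (not isolated)
16 | ring-A enone (C12=O, C13=C14), 2,9-bis-O-TBS, C9 vinyl | C=C(Br)CC[C@@H](O[Si](C)(C)C(C)(C)C)[C@@]1(C)C=CC(=O)[C@@H](C)[C@@H]1[C@@H](O[Si](C)(C)C(C)(C)C)C=C | intermediate
17 | C8 aldehyde (9-OTBS) of the ring-A enone | C=C(Br)CC[C@@H](O[Si](C)(C)C(C)(C)C)[C@@]1(C)C=CC(=O)[C@@H](C)[C@@H]1[C@@H](O[Si](C)(C)C(C)(C)C)C=O | intermediate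
18 | 1-methoxy-4-[(prop-2-yn-1-yloxy)methyl]benzene | C#CCOCc1ccc(OC)cc1 | starting material
19 | (E)-2-[3-(4-methoxybenzyloxy)prop-1-enyl]-4,4,5,5-tetramethyl-1,3,2-dioxaborolane | COc1ccc(COC/C=C/B2OC(C)(C)C(C)(C)O2)cc1 | intermediate
20 | (E)-2-[3-(4-methoxybenzyloxy)prop-2-enyl]-4,4,5,5-tetramethyl-1,3,2-dioxaborolane | COc1ccc(CO/C=C/CB2OC(C)(C)C(C)(C)O2)cc1 | intermediate (not isolated)
21 | homoallylic alcohol: 8-OH, 7-OPMB, C6=CH2 (7,8-anti, 8,9-anti), ring-A enone | C=C(Br)CC[C@@H](O[Si](C)(C)C(C)(C)C)[C@@]1(C)C=CC(=O)[C@@H](C)[C@@H]1[C@@H](O[Si](C)(C)C(C)(C)C)[C@@H](O)[C@@H](OCc2ccc(OC)cc2)C=C | intermediate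
22 | 8-O-TES ether of 21 | C=C(Br)CC[C@@H](O[Si](C)(C)C(C)(C)C)[C@@]1(C)C=CC(=O)[C@@H](C)[C@@H]1[C@@H](O[Si](C)(C)C(C)(C)C)[C@@H](O[Si](CC)(CC)CC)[C@@H](OCc2ccc(OC)cc2)C=C | intermediate
23 | 11-hydroxy enone (C11 as in the target) | C=C(Br)CC[C@@H](O[Si](C)(C)C(C)(C)C)[C@@]1(C)C=CC(=O)[C@@](C)(O)[C@@H]1[C@@H](O[Si](C)(C)C(C)(C)C)[C@@H](O[Si](CC)(CC)CC)[C@@H](OCc2ccc(OC)cc2)C=C | intermediate
24 | 11-O-trimethylsilyl C12 ethylene ketal | C=C(Br)CC[C@@H](O[Si](C)(C)C(C)(C)C)[C@@]1(C)C=CC2(OCCO2)[C@@](C)(O[Si](C)(C)C)[C@@H]1[C@@H](O[Si](C)(C)C(C)(C)C)[C@@H](O[Si](CC)(CC)CC)[C@@H](OCc2ccc(OC)cc2)C=C | intermediate (not isolated)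
25 | C12 ethylene ketal, free 11-OH | C=C(Br)CC[C@@H](O[Si](C)(C)C(C)(C)C)[C@@]1(C)C=CC2(OCCO2)[C@@](C)(O)[C@@H]1[C@@H](O[Si](C)(C)C(C)(C)C)[C@@H](O[Si](CC)(CC)CC)[C@@H](OCc2ccc(OC)cc2)C=C | intermediate
26 | seco C6 aldehyde (7-OPMB, 8-OTES, 9-OTBS, C5 vinyl bromide) | C=C(Br)CC[C@@H](O[Si](C)(C)C(C)(C)C)[C@@]1(C)C=CC2(OCCO2)[C@@](C)(O)[C@@H]1[C@@H](O[Si](C)(C)C(C)(C)C)[C@@H](O[Si](CC)(CC)CC)[C@@H](OCc2ccc(OC)cc2)C=O | intermediate
27 | ten-membered allylic alcohol (6-OH syn to 7-OPMB, exocyclic C5=C16) | C=C1CC[C@@H](O[Si](C)(C)C(C)(C)C)[C@@]2(C)C=CC3(OCCO3)[C@@](C)(O)[C@@H]2[C@@H](O[Si](C)(C)C(C)(C)C)[C@@H](O[Si](CC)(CC)CC)[C@@H](OCc4ccc(OC)cc4)[C@@H]1O | intermediate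
28 | C6 chloride (7-OPMB, 8-OTES) | C=C1CC[C@@H](O[Si](C)(C)C(C)(C)C)[C@@]2(C)C=CC3(OCCO3)[C@@](C)(O)[C@@H]2[C@@H](O[Si](C)(C)C(C)(C)C)[C@@H](O[Si](CC)(CC)CC)[C@@H](OCc4ccc(OC)cc4)[C@H]1Cl | intermediate
29 | 6-chloro-7-ol (8-OTES) | C=C1CC[C@@H](O[Si](C)(C)C(C)(C)C)[C@@]2(C)C=CC3(OCCO3)[C@@](C)(O)[C@@H]2[C@@H](O[Si](C)(C)C(C)(C)C)[C@@H](O[Si](CC)(CC)CC)[C@@H](O)[C@H]1Cl | intermediate
30 | 2-bromopropanoyl bromide (racemic) | CC(Br)C(=O)Br | starting material
31 | 6-chloro-7-(2-bromopropanoate), 8-OTES (bromide epimers) | C=C1CC[C@@H](O[Si](C)(C)C(C)(C)C)[C@@]2(C)C=CC3(OCCO3)[C@@](C)(O)[C@@H]2[C@@H](O[Si](C)(C)C(C)(C)C)[C@@H](O[Si](CC)(CC)CC)[C@@H](OC(=O)C(C)Br)[C@H]1Cl | intermediate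
32 | 6-chloro-7-(2-bromopropanoate) 8-ol (bromide epimers) | C=C1CC[C@@H](O[Si](C)(C)C(C)(C)C)[C@@]2(C)C=CC3(OCCO3)[C@@](C)(O)[C@@H]2[C@@H](O[Si](C)(C)C(C)(C)C)[C@@H](O)[C@@H](OC(=O)C(C)Br)[C@H]1Cl | intermediate
33 | ten-membered C8 ketone with C6 chloride and C7 2-bromopropanoate (bromide epimers); key-step precursor | C=C1CC[C@@H](O[Si](C)(C)C(C)(C)C)[C@@]2(C)C=CC3(OCCO3)[C@@](C)(O)[C@@H]2[C@@H](O[Si](C)(C)C(C)(C)C)C(=O)[C@@H](OC(=O)C(C)Br)[C@H]1Cl | intermediate
34 | chlorinated tricyclic hydroxy-lactone, 2,9-bis-O-TBS, C12 ketal; key-step product | C=C1CC[C@@H](O[Si](C)(C)C(C)(C)C)[C@@]2(C)C=CC3(OCCO3)[C@@](C)(O)[C@@H]2[C@@H](O[Si](C)(C)C(C)(C)C)[C@]2(O)[C@@H](C)C(=O)O[C@H]2[C@H]1Cl | intermediate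
35 | 2,9-di-O-deacetyl target (tetraol enone lactone) | C=C1CC[C@@H](O)[C@@]2(C)C=CC(=O)[C@@](C)(O)[C@@H]2[C@@H](O)[C@]2(O)[C@@H](C)C(=O)O[C@H]2[C@H]1Cl | intermediate
36 | CNP0261648.1 | C=C1CC[C@@H](OC(C)=O)[C@@]2(C)C=CC(=O)[C@@](C)(O)[C@@H]2[C@@H](OC(C)=O)[C@]2(O)[C@@H](C)C(=O)O[C@H]2[C@H]1Cl | target

Total step count: 28. Longest linear sequence: 27 steps (steps 1–13 and 15–28; step 14 prepares the allylboron reagent).

Steps most likely to fail

Step 26 (key step). What may go wrong: protonation of the samarium enolate before it cyclises (simple debromination), reductive loss of the C7 acyloxy group through a C8 ketyl, or attack on the wrong ketone face. Fallback: the C8–C17 aldol bond is made intermolecularly and the lactone is closed afterwards. The fallback sets out from chloride 28: buffered HF·pyridine frees the C8 hydroxyl to give the 7-O-PMB 8-alcohol F6; Dess–Martin oxidation gives the 7-O-PMB 8-ketone F7; a zinc Reformatsky reaction with ethyl 2-bromopropanoate (zinc chelated between the C7 ether oxygen and the ketone, attack anti to C6, which corresponds to the trans-fused series) gives the β-hydroxy ester F8; DDQ removes the PMB group to give the 7-hydroxy ester F9, which lactonises (PPTS, CH2Cl2) with loss of ethanol and rejoins the route at 34.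

Step 20. What may go wrong: oligomerisation competing with ten-ring closure, and poor facial selectivity at the C6 aldehyde. Fallback for the facial problem: C6 is set by reduction instead of by the cyclisation. From 26 the ring closure is run without regard to C6; the 6-epi allylic alcohol F1, alone or mixed with 27, is oxidised with Dess–Martin periodinane to the single α-methylene ketone F2, and this is reduced 1,2 with (R)-Me-CBS/catecholborane (reagent control with the alkenyl carbon C5 as the larger ketone substituent, in agreement with Felkin attack anti to the C7 ether) to return to 27.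

Step 21. What may go wrong: allylic transposition (SN2′ attack giving the primary C16 chloride), elimination, or incomplete inversion. Fallback: chloride is delivered by opening an acetoxonium ion instead of a phosphonium salt. From 27, DDQ gives the 6,7-diol F3; trimethyl orthoacetate with PPTS gives the cyclic orthoacetate F4; TMSCl opens the derived dioxolanylium ion at the allylic C6 with inversion (Kolb–Sharpless halohydrin ester synthesis) to give the 6-chloro 7-acetate F5; DIBAL-H at −78 °C removes the acetate reductively (a basic cleavage would close the epoxide) and rejoins the route at 29.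

Further compounds
F1 | step 20 | 6-epi-27 (ten-membered allylic alcohol, 6-OH anti to 7-OPMB) | C=C1CC[C@@H](O[Si](C)(C)C(C)(C)C)[C@@]2(C)C=CC3(OCCO3)[C@@](C)(O)[C@@H]2[C@@H](O[Si](C)(C)C(C)(C)C)[C@@H](O[Si](CC)(CC)CC)[C@@H](OCc4ccc(OC)cc4)[C@H]1O
F2 | step 20 | ten-membered C6 ketone (α-methylene ketone, 7-OPMB, 8-OTES) | C=C1CC[C@@H](O[Si](C)(C)C(C)(C)C)[C@@]2(C)C=CC3(OCCO3)[C@@](C)(O)[C@@H]2[C@@H](O[Si](C)(C)C(C)(C)C)[C@@H](O[Si](CC)(CC)CC)[C@@H](OCc4ccc(OC)cc4)C1=O
F3 | step 21 | 6,7-syn-diol (8-OTES) | C=C1CC[C@@H](O[Si](C)(C)C(C)(C)C)[C@@]2(C)C=CC3(OCCO3)[C@@](C)(O)[C@@H]2[C@@H](O[Si](C)(C)C(C)(C)C)[C@@H](O[Si](CC)(CC)CC)[C@@H](O)[C@@H]1O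
F4 | step 21 | 6,7-O-(1-methoxyethylidene) cyclic orthoacetate (orthoester carbon epimers) | C=C1CC[C@@H](O[Si](C)(C)C(C)(C)C)[C@@]2(C)C=CC3(OCCO3)[C@@](C)(O)[C@@H]2[C@@H](O[Si](C)(C)C(C)(C)C)[C@@H](O[Si](CC)(CC)CC)[C@H]4OC(C)(OC)O[C@H]14
F5 | step 21 | 6-chloro 7-acetate (8-OTES) | C=C1CC[C@@H](O[Si](C)(C)C(C)(C)C)[C@@]2(C)C=CC3(OCCO3)[C@@](C)(O)[C@@H]2[C@@H](O[Si](C)(C)C(C)(C)C)[C@@H](O[Si](CC)(CC)CC)[C@@H](OC(C)=O)[C@H]1Cl
F6 | step 26 | 6-chloro 7-O-PMB 8-alcohol | C=C1CC[C@@H](O[Si](C)(C)C(C)(C)C)[C@@]2(C)C=CC3(OCCO3)[C@@](C)(O)[C@@H]2[C@@H](O[Si](C)(C)C(C)(C)C)[C@@H](O)[C@@H](OCc4ccc(OC)cc4)[C@H]1Cl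
F7 | step 26 | 6-chloro 7-O-PMB 8-ketone | C=C1CC[C@@H](O[Si](C)(C)C(C)(C)C)[C@@]2(C)C=CC3(OCCO3)[C@@](C)(O)[C@@H]2[C@@H](O[Si](C)(C)C(C)(C)C)C(=O)[C@@H](OCc4ccc(OC)cc4)[C@H]1Cl
F8 | step 26 | ethyl 2-(8-hydroxy-7-O-PMB bicycle-8-yl)propanoate (Reformatsky adduct) | C=C1CC[C@@H](O[Si](C)(C)C(C)(C)C)[C@@]2(C)C=CC3(OCCO3)[C@@](C)(O)[C@@H]2[C@@H](O[Si](C)(C)C(C)(C)C)[C@](O)([C@@H](C)C(=O)OCC)[C@@H](OCc4ccc(OC)cc4)[C@H]1Cl
F9 | step 26 | 7,8-dihydroxy ester (PMB removed) | C=C1CC[C@@H](O[Si](C)(C)C(C)(C)C)[C@@]2(C)C=CC3(OCCO3)[C@@](C)(O)[C@@H]2[C@@H](O[Si](C)(C)C(C)(C)C)[C@](O)([C@@H](C)C(=O)OCC)[C@@H](O)[C@H]1Cl
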